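**Plan**

- Retrosynthesis: the two O-benzyl groups are removed first; then the aryl C–CH2 bond on C3 is cut (zinc homoenolate + aryl bromide). That CH2 is folded back onto the lactone carbonyl carbon C2 as a cyclopropane (temporary C2–CH2 bond). Then the CH2–C3 bond (cyclopropanation), C3–O, the lactone O1–C2 bond and C3–C4 (auxiliary alkylation) are cut.
- Forward: C3–C4 alkylation → γ-lactone → C3 oxygenation and O-benzylation → silyl ketene acetal → cyclopropanation to a 2-oxabicyclo[3.1.0]hexane → strain-release opening and arylation → hydrogenolysis.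
- Enabling feature: the benzylic CH2 is β to the lactone carbonyl C2 across the fully substituted C3 (the array O1–C2(=O)–C3–CH2 is an ester homoenolate, and C3 has no hydrogen). The CH2 can therefore be stored as C6 of a 1-siloxy-2-oxabicyclo[3.1.0]hexane fused on C2–C3 and released as a carbon nucleophile toward an aryl electrophile (polarity reversal of a normally electrophilic β-carbon).
- Stereochemistry: C4 comes from the (S)-4-benzyloxazolidinone auxiliary. C3 comes from cyclopropanation of the planar ketene acetal anti to the C4 benzyl group, which places C3–O cis and the CH2 trans to it; ring opening and coupling do not touch C3.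

Key step: step 9

Remarks: Compounds 11 and 12 are expected as C3 epimer mixtures (trans epimer drawn). Both epimers give the same planar ketene acetal 14, so the mixture is carried forward. The C4 descriptor changes from R (9) to S (11 onward) through a CIP priority change only; the geometry is unchanged.

**Step 1**
Reactants: 1 3-(3,4-dimethoxyphenyl)propanoic acid; 2 (S)-4-benzyloxazolidin-2-one
Product: 4 (S)-4-benzyl-3-[3-(3,4-dimethoxyphenyl)propanoyl]oxazolidin-2-one, via mixed pivalic anhydride 3 (not isolated)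
Conditions: PivCl, Et3N, THF, −20 °C; then LiCl, 2, −20 °C → rt
Reagents that add atoms: none
Why: N-acylation of the oxazolidinone through the mixed anhydride under LiCl/Et3N conditions is routine and forms no stereocentre.

**Step 2**
Reactants: 4 (S)-4-benzyl-3-[3-(3,4-dimethoxyphenyl)propanoyl]oxazolidin-2-one; 5 tert-butyl bromoacetate
Product: 7 tert-butyl (R)-3-[(S)-4-benzyl-2-oxooxazolidine-3-carbonyl]-4-(3,4-dimethoxyphenyl)butanoate, via sodium enolate 6 (not isolated)
Conditions: NaHMDS, THF, −78 °C; then 5, −78 → −40 °C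
Reagents that add atoms: none
Why: Evans asymmetric alkylation: the chelated (Z)-enolate is alkylated on the face opposite the auxiliary benzyl group, which sets the future C4 stereocentre.

**Step 3**
Reactants: 7 tert-butyl (R)-3-[(S)-4-benzyl-2-oxooxazolidine-3-carbonyl]-4-(3,4-dimethoxyphenyl)butanoate
Product: 9 (R)-4-(3,4-dimethoxybenzyl)dihydrofuran-2(3H)-one, via hydroxy tert-butyl ester 8 (not isolated)
Conditions: LiBH4, MeOH (1 equiv), THF, 0 °C; aqueous work-up; then p-TsOH·H2O (cat.), toluene, 80 °C
Reagents that add atoms: none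
Why: Reductive removal of the auxiliary gives the primary alcohol without touching the tert-butyl ester, and acid then cleaves that ester and closes the γ-lactone, leaving the stereocentre untouched.

**Step 4**
Reactants: 9 (R)-4-(3,4-dimethoxybenzyl)dihydrofuran-2(3H)-one
Product: 11 (3R,4S)-4-(3,4-dimethoxybenzyl)-3-hydroxydihydrofuran-2(3H)-one, via sodium enolate 10 (not isolated)
Conditions: NaHMDS, THF, −78 °C; 2-(phenylsulfonyl)-3-phenyloxaziridine, −78 °C; AcOH quench
Reagents that add atoms: 2-(phenylsulfonyl)-3-phenyloxaziridine, O=S(=O)(c1ccccc1)N1OC1c1ccccc1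
Why: Oxaziridine hydroxylation of the lactone enolate should deliver oxygen anti to the C4 benzyl group (trans epimer major), and the C3 configuration is of no consequence because C3 becomes planar again in step 6.

**Step 5**
Reactants: 11 (3R,4S)-4-(3,4-dimethoxybenzyl)-3-hydroxydihydrofuran-2(3H)-one
Product: 12 (3R,4S)-3-(benzyloxy)-4-(3,4-dimethoxybenzyl)dihydrofuran-2(3H)-one
Conditions: BnBr, Ag2O, 4 Å MS, CH2Cl2, rt, dark
Reagents that add atoms: benzyl bromide, BrCc1ccccc1
Why: Silver(I) oxide-promoted Williamson etherification benzylates the α-hydroxy lactone without strong base, and the benzyl ether is a weak donor and poor leaving group on C3 that is removed with the phenol benzyl ether at the end.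

**Step 6**
Reactants: 12 (3R,4S)-3-(benzyloxy)-4-(3,4-dimethoxybenzyl)dihydrofuran-2(3H)-one
Product: 14 {[(S)-3-(benzyloxy)-4-(3,4-dimethoxybenzyl)-4,5-dihydrofuran-2-yl]oxy}trimethylsilane, via lithium enolate 13 (not isolated)
Conditions: LDA (commercial solution), THF, −78 °C; TMSCl, −78 → 0 °C; evaporation, pentane, filtration under Ar (used crude)
Reagents that add atoms: chlorotrimethylsilane, C[Si](C)(C)Cl
Why: Kinetic enolisation and O-silylation of the lactone enolate should give the tetrasubstituted ketene silyl acetal, in which C3 is planar and only the C4 stereocentre remains.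

**Step 7**
Reactants: 14 {[(S)-3-(benzyloxy)-4-(3,4-dimethoxybenzyl)-4,5-dihydrofuran-2-yl]oxy}trimethylsilane
Product: 15 (1S,4S,5S)-5-(benzyloxy)-4-(3,4-dimethoxybenzyl)-1-[(trimethylsilyl)oxy]-2-oxabicyclo[3.1.0]hexane
Conditions: Et2Zn, CH2I2, hexane/toluene, 0 °C → rt; pyridine quench, filtration through basic alumina
Reagents that add atoms: diiodomethane, ICI
Why: Simmons–Smith cyclopropanation (Furukawa variant) of the electron-rich ketene acetal C2=C3 bond should occur on the face anti to the C4 benzyl group, so the new CH2 ends trans and the C3–O bond cis to that group, which sets the quaternary stereocentre.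

**Step 8**
Reactants: 16 4-bromo-2-methoxyphenol
Product: 17 1-(benzyloxy)-4-bromo-2-methoxybenzene
Conditions: BnBr, K2CO3, acetone, reflux
Reagents that add atoms: benzyl bromide, BrCc1ccccc1
Why: Williamson etherification protects the phenol and provides the aryl electrophile.

**Step 9**
Reactants: 15 (1S,4S,5S)-5-(benzyloxy)-4-(3,4-dimethoxybenzyl)-1-[(trimethylsilyl)oxy]-2-oxabicyclo[3.1.0]hexane; 17 1-(benzyloxy)-4-bromo-2-methoxybenzene
Product: 19 (3S,4S)-3-(benzyloxy)-3-[4-(benzyloxy)-3-methoxybenzyl]-4-(3,4-dimethoxybenzyl)dihydrofuran-2(3H)-one, via zinc homoenolate 18 (not isolated)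
Conditions: ZnCl2 (1.1 equiv), Et2O, rt; volatiles removed in vacuo; then 17, Pd2(dba)3 (2.5 mol %), SPhos (10 mol %), DMA/THF, rt → 40 °C
Reagents that add atoms: none
Why: Proposed new method: ZnCl2 attacks the electron-rich C1–C6 bond of the cyclopropanone silyl ketal at the unsubstituted C6, the cation developing at C1 is stabilised by its two oxygens, chloride takes the silyl group, and release of ring strain together with formation of the lactone C=O gives the carbonyl-chelated β-zincio lactone 18; oxidative addition of 17 to Pd(0)/SPhos, transmetalation and C(sp2)–C(sp3) reductive elimination then form the aryl–CH2 bond. The closest known reaction types are the Pd-catalysed arylation of zinc ester homoenolates generated from 1-alkoxy-1-siloxycyclopropanes and the Negishi coupling of serine-derived β-amido zinc ester homoenolates; what has not been shown is a lactone-fused cyclopropane that carries an ether oxygen on the carbon next to the zinc-bearing CH2. No ring is closed: the three-membered ring C1–C5–C6 is opened and the γ-lactone carbonyl is restored. No stereocentre is created; C3 and C4 are bystanders, so the configuration set by the cyclopropanation in step 7 is carried into 19 unchanged. The step needs C1–C6 rather than C5–C6 or C1–C5 cleavage, secured by the doubly oxygenated C1 and the unhindered CH2, and it needs coupling to outrun β-alkoxide elimination to the α-methylene lactone, which should be held back by chelation of zinc to the lactone carbonyl (C–Zn kept gauche to C3–OBn), by benzyloxide being a poor leaving group, by the amide co-solvent and by the fast biarylphosphine catalyst. β-Hydride elimination at palladium cannot occur because C3 bears no hydrogen.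

**Step 10**
Reactants: 19 (3S,4S)-3-(benzyloxy)-3-[4-(benzyloxy)-3-methoxybenzyl]-4-(3,4-dimethoxybenzyl)dihydrofuran-2(3H)-one
Product: 20 trachelogenin, (3S,4S)-4-(3,4-dimethoxybenzyl)-3-hydroxy-3-(4-hydroxy-3-methoxybenzyl)dihydrofuran-2(3H)-one
Conditions: H2 (1 atm), Pd(OH)2/C, EtOAc/EtOH, rt
Reagents that add atoms: none
Why: Hydrogenolysis cleaves both benzyl ethers at their benzylic C–O bonds, while the homobenzylic tertiary C3–O bond, the lactone and the methyl ethers should remain intact.

**Compound list**

1 | 3-(3,4-dimethoxyphenyl)propanoic acid | COc1ccc(CCC(=O)O)cc1OC | starting material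
2 | (S)-4-benzyloxazolidin-2-one | O=C1N[C@@H](Cc2ccccc2)CO1 | starting material
3 | 3-(3,4-dimethoxyphenyl)propanoic pivalic anhydride | COc1ccc(CCC(=O)OC(=O)C(C)(C)C)cc1OC | intermediate
4 | (S)-4-benzyl-3-[3-(3,4-dimethoxyphenyl)propanoyl]oxazolidin-2-one | COc1ccc(CCC(=O)N2C(=O)OC[C@@H]2Cc2ccccc2)cc1OC | intermediate
5 | tert-butyl bromoacetate | CC(C)(C)OC(=O)CBr | starting material
6 | sodium (Z)-enolate of 4 | [Na+].[O-]/C(=C\Cc1ccc(OC)c(OC)c1)N1C(=O)OC[C@@H]1Cc1ccccc1 | intermediate
7 | tert-butyl (R)-3-[(S)-4-benzyl-2-oxooxazolidine-3-carbonyl]-4-(3,4-dimethoxyphenyl)butanoate | CC(C)(C)OC(=O)C[C@@H](Cc1ccc(OC)c(OC)c1)C(=O)N1C(=O)OC[C@@H]1Cc1ccccc1 | intermediate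
8 | tert-butyl (R)-4-(3,4-dimethoxyphenyl)-3-(hydroxymethyl)butanoate | CC(C)(C)OC(=O)C[C@@H](Cc1ccc(OC)c(OC)c1)CO | intermediate
9 | (R)-4-(3,4-dimethoxybenzyl)dihydrofuran-2(3H)-one | O=C1OC[C@H](Cc2ccc(OC)c(OC)c2)C1 | intermediate
10 | sodium (R)-4-(3,4-dimethoxybenzyl)-4,5-dihydrofuran-2-olate | [Na+].[O-]C1=C[C@@H](Cc2ccc(OC)c(OC)c2)CO1 | intermediate
11 | (3R,4S)-4-(3,4-dimethoxybenzyl)-3-hydroxydihydrofuran-2(3H)-one (trans, major epimer) | O[C@H]1C(=O)OC[C@@H]1Cc1ccc(OC)c(OC)c1 | intermediate
12 | (3R,4S)-3-(benzyloxy)-4-(3,4-dimethoxybenzyl)dihydrofuran-2(3H)-one | c1ccccc1CO[C@H]1C(=O)OC[C@@H]1Cc1ccc(OC)c(OC)c1 | intermediate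
13 | lithium (S)-3-(benzyloxy)-4-(3,4-dimethoxybenzyl)-4,5-dihydrofuran-2-olate | [Li+].[O-]C1=C(OCc2ccccc2)[C@@H](Cc2ccc(OC)c(OC)c2)CO1 | intermediate
14 | {[(S)-3-(benzyloxy)-4-(3,4-dimethoxybenzyl)-4,5-dihydrofuran-2-yl]oxy}trimethylsilane | C[Si](C)(C)OC1=C(OCc2ccccc2)[C@@H](Cc2ccc(OC)c(OC)c2)CO1 | intermediate
15 | (1S,4S,5S)-5-(benzyloxy)-4-(3,4-dimethoxybenzyl)-1-[(trimethylsilyl)oxy]-2-oxabicyclo[3.1.0]hexane | C[Si](C)(C)O[C@@]12C[C@]1(OCc1ccccc1)[C@@H](Cc1ccc(OC)c(OC)c1)CO2 | intermediate
16 | 4-bromo-2-methoxyphenol | COc1cc(Br)ccc1O | starting material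
17 | 1-(benzyloxy)-4-bromo-2-methoxybenzene | COc1cc(Br)ccc1OCc1ccccc1 | intermediate
18 | chloro{[(3S,4S)-3-(benzyloxy)-4-(3,4-dimethoxybenzyl)-2-oxotetrahydrofuran-3-yl]methyl}zinc | Cl[Zn]C[C@@]1(OCc2ccccc2)C(=O)OC[C@@H]1Cc1ccc(OC)c(OC)c1 | intermediate
19 | (3S,4S)-3-(benzyloxy)-3-[4-(benzyloxy)-3-methoxybenzyl]-4-(3,4-dimethoxybenzyl)dihydrofuran-2(3H)-one | COc1cc(C[C@@]2(OCc3ccccc3)C(=O)OC[C@@H]2Cc2ccc(OC)c(OC)c2)ccc1OCc1ccccc1 | intermediate
20 | trachelogenin, (3S,4S)-4-(3,4-dimethoxybenzyl)-3-hydroxy-3-(4-hydroxy-3-methoxybenzyl)dihydrofuran-2(3H)-one | COc1cc(C[C@@]2(O)C(=O)OC[C@@H]2Cc2ccc(OC)c(OC)c2)ccc1O | target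

**Step count and risks**

Total step count: 10. Longest linear sequence: 9 steps (steps 1–7, 9, 10).

Steps most likely to fail:

1. Step 9 (proposed new method). The zinc or palladium homoenolate may lose benzyloxide by β-elimination, giving the exocyclic alkene; the carbon–zinc bond may be protonated; or the wrong cyclopropane bond may cleave. The fallback uses known chemistry and forms the same aryl–CH2 bond from an epoxide instead of the cyclopropane. It sets out from 11 and returns to the route at 20. The dianion of 11 (LDA, 2.2 equiv, THF/DMPU, −78 °C) is hydroxymethylated with monomeric formaldehyde anti to the C4 benzyl group to give (3R,4S)-4-(3,4-dimethoxybenzyl)-3-hydroxy-3-(hydroxymethyl)dihydrofuran-2(3H)-one F1. Selective sulfonylation of the primary hydroxyl (TsCl, pyridine, 0 °C) should give [(3R,4S)-4-(3,4-dimethoxybenzyl)-3-hydroxy-2-oxotetrahydrofuran-3-yl]methyl 4-methylbenzenesulfonate F2, which closes with K2CO3 in MeCN to the spiro-epoxide (3R,7S)-7-(3,4-dimethoxybenzyl)-1,5-dioxaspiro[2.4]heptan-4-one F3. Copper-catalysed opening of the epoxide at its CH2 terminus (CuI 10 mol %, THF, −40 → −20 °C) by [4-(benzyloxy)-3-methoxyphenyl]magnesium bromide F4, made from 17 and Mg, should give (3S,4S)-3-[4-(benzyloxy)-3-methoxybenzyl]-4-(3,4-dimethoxybenzyl)-3-hydroxydihydrofuran-2(3H)-one F5. Hydrogenolysis of F5 under the step 10 conditions gives 20.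

2. Step 7. Zinc iodide species may open or protodesilylate the acid-labile cyclopropanone ketal during the reaction or work-up, and facial selectivity on the tetrasubstituted alkene may be incomplete. The fallback installs the one-carbon unit by enolate alkylation and joins the fragments by a radical cross-electrophile coupling. It sets out from 12 (through its enolate 13) and returns at 19. Enolate 13 is alkylated with diiodomethane (THF/DMPU, −78 → −20 °C), again anti to the C4 benzyl group, to give (3S,4S)-3-(benzyloxy)-4-(3,4-dimethoxybenzyl)-3-(iodomethyl)dihydrofuran-2(3H)-one F6. Nickel-catalysed reductive coupling of this iodide with 17 (NiBr2·glyme, 4,4′-di-tert-butyl-2,2′-bipyridine, Mn, DMA) should give 19 through a primary alkyl radical, which does not expel the β-alkoxy group.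

3. Step 10. Hydrogenolysis of the hindered tertiary benzyl ether may be incomplete while the aryl ether is cleaved, and forcing conditions risk arene saturation. The fallback is Lewis-acid debenzylation in place of hydrogenolysis: 19 is treated with BCl3 and pentamethylbenzene as cation scavenger (CH2Cl2, −78 °C), which should cleave both benzyl ethers at the benzyl–oxygen bond and spare the methyl ethers. It sets out from 19 and returns at 20; it makes no new compound (F0).

**Further compounds**

F1 | step 9 | (3R,4S)-4-(3,4-dimethoxybenzyl)-3-hydroxy-3-(hydroxymethyl)dihydrofuran-2(3H)-one | OC[C@@]1(O)C(=O)OC[C@@H]1Cc1ccc(OC)c(OC)c1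
F2 | step 9 | [(3R,4S)-4-(3,4-dimethoxybenzyl)-3-hydroxy-2-oxotetrahydrofuran-3-yl]methyl 4-methylbenzenesulfonate | Cc1ccc(cc1)S(=O)(=O)OC[C@@]1(O)C(=O)OC[C@@H]1Cc1ccc(OC)c(OC)c1
F3 | step 9 | (3R,7S)-7-(3,4-dimethoxybenzyl)-1,5-dioxaspiro[2.4]heptan-4-one | C1O[C@@]12C(=O)OC[C@@H]2Cc2ccc(OC)c(OC)c2
F4 | step 9 | [4-(benzyloxy)-3-methoxyphenyl]magnesium bromide | COc1cc([Mg]Br)ccc1OCc1ccccc1
F5 | step 9 | (3S,4S)-3-[4-(benzyloxy)-3-methoxybenzyl]-4-(3,4-dimethoxybenzyl)-3-hydroxydihydrofuran-2(3H)-one | COc1cc(C[C@@]2(O)C(=O)OC[C@@H]2Cc2ccc(OC)c(OC)c2)ccc1OCc1ccccc1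
F6 | step 7 | (3S,4S)-3-(benzyloxy)-4-(3,4-dimethoxybenzyl)-3-(iodomethyl)dihydrofuran-2(3H)-one | IC[C@@]1(OCc2ccccc2)C(=O)OC[C@@H]1Cc1ccc(OC)c(OC)c1
F0 | step 10 | none | none
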